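A slow carry-off keeps released group in the flask, with a half-life of 102 s at 60 °C, and target is what it attacks during that stay.

    target + released group → side product (k1 = 0.013 M⁻¹ s⁻¹, Ea1 = 66.0 kJ mol⁻¹)
    released group → by-product carried off (k2 = 0.0068 s⁻¹, Ea2 = 92.0 kJ mol⁻¹)
    substrate + reagent ⇌ target + released group (K3 = 24, k3 = 0.13 M⁻¹ s⁻¹, Ea3 = 45.0 kJ mol⁻¹, ΔH3 = −22.0 kJ mol⁻¹)
    target ⇌ isomer of the product (K4 = 1.7, k4 = 0.066 s⁻¹, Ea4 = 75.0 kJ mol⁻¹, ΔH4 = −36.0 kJ mol⁻¹)
    (constants at 60 °C)

| setting | north | west | south-west |
|---|---|---|---|
| substrate | 1.0 M | 1.0 M | 1.0 M |
| reagent | 1.30 M | 1.30 M | 1.30 M |
| temperature | 75 °C | 90 °C | 60 °C |
| time | 50 s | 50 s | 50 s |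

- the constants hold at 60 °C; other temperatures follow from the activation energies and enthalpies

* the flask with the highest amount of target, in percent of the substrate charged ("all alike" if they lie within 1.5 percentage points) (north / west / south-west / all alike)
* final target, as a percentage of the substrate charged, in north
* final target, as a percentage of the substrate charged, in west
* final target, as a percentage of the substrate charged, in south-west

- **First instants.** Substrate is the limiting reagent and gives target and released group one for one. In south-west its pseudo-first-order half-life at charged reagent is about 4.10 s, and this forward step speeds up 3.8-fold from south-west to west.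
- **Pool.** Target and isomer relax in 0.412 s in west and 6.61 s in south-west, both short against the time, so they are reckoned as one pool. Target's share s of that pool is 37.0% in south-west, 50.7% in north and 63.3% in west.
- **Middle.** This reckoning lets each released group either be carried off or capture a target, and it ignores the fall back to substrate. Let p be the fraction of the charge left in the pool, and E the carry-off constant over the capture constant times s times charged substrate. The captured share at that p is p/(p+E), and the estimate sets this share equal to the fraction lost. In west E is 1.80, the escape number. In north it is 1.54, and in south-west 1.41.
- **End.** Solving for the fraction left gives p of 71.5% in west, 69.1% in north and 67.6% in south-west. This reckoning therefore gives 45.2% of target in west and 35.1% in north, both estimates for a run in which released group has been used up. North's carry-off half-life of 24.4 s stands against a time of 50 s, so the north figure is rough at the asked time.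
- **South-west unfinished.** The carry-off half-life in south-west is longer than the time, so the reckoned end value of 25.0% belongs to a later moment than the asked one. This reckoning puts target in south-west at the asked time above 25.0% and below 37.0%. With south-west taken at that upper figure, the flask with most by this reckoning is west.
- **Forecast.** It names west, with 37% (33% to 42%) in north, 45% (40% to 50%) in west and 32% (28% to 36%) in south-west. Its ground is that the “isomer equilibrium shifts back toward the target on heating”.
- **Result.** The flask with most is west, with 35.8% in north, 45.4% in west and 30.1% in south-west, so the forecast holds.
- **Deciding comparison.** At 50.0 s in west, released group has a half-life of 6.6 s by carry-off and 16 s by capture, so carry-off runs faster, by a factor of 2.50.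
- **Second flask.** With 0.25 M of substrate at west's temperature, E grows to 7.18, p to 89.0% and target to 56.3%. The simulation gives 56.4%.

(Its constants are invented; the rest is arithmetic.)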